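**Plan**

- Retrosynthesis: the side chain is cut at C2′–C3′ (SN2′ alkylation of an oxidised C5 prenyl group), the dihydrofuran at O1–C2 (phenoxide opening of a prenyl epoxide), and both aryl–CH2 bonds back to a 2,6-dihydroxy-4-methoxybenzophenone. Ring A is then cut between the aroyl-bearing carbon and a neighbouring C–OH carbon, and the aroyl C–CH2 bond leads to 4-methoxy-6-methylpyran-2-one and a 3-oxygenated benzoate.
- Enabling feature: ring A carries oxygen on three alternate carbons (C4 OMe, C6 OH, C7a O), with the aroyl group on C7 between two of them and the methyl ether para to it. This is the pattern of a cyclised 3,5,7-trioxo acid, which a 6-(2-aryl-2-oxoethyl)-4-methoxypyran-2-one holds in masked form.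
- Forward order: pyranone acylation; ring A by magnesium-mediated Claisen cyclisation; first prenyl group and dihydrofuran ring; second prenyl group by O-alkylation and Claisen rearrangement; allylic chloride; side chain by copper-catalysed SN2′ alkylation; deprotection.
- Stereochemistry: C2 of the dihydrofuran (S) comes from a Shi epoxidation (R epoxide) followed by invertive 5-exo opening. C2′ of the side chain (R) comes from a chiral copper–phosphoramidite catalyst.

Key step: step 3

Assumption: the (S,S,S) antipode of the phosphoramidite ligand in step 15 is taken to deliver the 2′R centre; the sense is to be verified on the first run and the mirror-image ligand used if it proves opposite.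

**Route**

Step 1
Reactants: 1 methyl 3-hydroxybenzoate
Product: 2 methyl 3-(methoxymethoxy)benzoate
Conditions: MOMCl, iPr2NEt, CH2Cl2, 0 °C → rt
Reagents that add atoms: chloromethyl methyl ether, COCCl
Why: Williamson-type O-alkylation of the phenol gives an acetal ether that should withstand every basic, oxidative and organometallic step that follows and keeps the phenoxide from deactivating the ester in step 2.

Step 2
Reactants: 3 4-methoxy-6-methyl-2H-pyran-2-one; 2 methyl 3-(methoxymethoxy)benzoate
Product: 4 4-methoxy-6-{2-[3-(methoxymethoxy)phenyl]-2-oxoethyl}-2H-pyran-2-one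
Conditions: LiN(SiMe3)2 (2.2 equiv), THF, −78 °C; then 2, −78 → 0 °C; aq. NH4Cl
Reagents that add atoms: none
Why: Vinylogous deprotonation of the 6-methyl group gives an extended enolate that undergoes a crossed Claisen acylation with the non-enolisable ester, the second equivalent of base taking up the more acidic product and so preventing double acylation.

Step 3
Reactants: 4 4-methoxy-6-{2-[3-(methoxymethoxy)phenyl]-2-oxoethyl}-2H-pyran-2-one
Product: 6 (2,6-dihydroxy-4-methoxyphenyl)[3-(methoxymethoxy)phenyl]methanone, via ring-opened diketo enoate 5 (not isolated)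
Conditions: Mg(OMe)2 (4 equiv, solution in MeOH), MeOH, reflux; then 1 M HCl
Reagents that add atoms: none
Why: Methoxide adds to the lactone carbonyl of 4 and the ring opens to the magnesium chelate of triketo ester 5, in which the ester and the diketone chain stay on the same side of the enol ether double bond as they were in the ring. The carbon between the two ketone carbonyls, held as a magnesium 1,3-diketonate, attacks the ester carbonyl in an intramolecular Claisen (Dieckmann-type) condensation, methoxide leaves and enolisation gives the arene; the closest known reaction type is the magnesium-alkoxide-mediated conversion of 6-(2-oxoalkyl)-4-methoxypyran-2-ones into acylphloroglucinol monomethyl ethers. Ring A closes in the 6-exo-trig mode, the ester carbonyl oxygen lying outside the new ring. No stereocentre is formed. The step needs Claisen over aldol selectivity (attack of the enoate α-carbon on the aryl ketone would give a resorcylate), and this is secured by the magnesium chelate, which makes the diketone carbon the nucleophile and deactivates the aryl ketone as an electrophile, and by the cis arrangement of ester and chain inherited from the pyranone. The enol ether oxygen of the pyranone ends up as the methyl ether para to the aroyl group, so the three ring oxygens emerge differentiated.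

Step 4
Reactants: 6 (2,6-dihydroxy-4-methoxyphenyl)[3-(methoxymethoxy)phenyl]methanone; 7 prenyl bromide (1-bromo-3-methylbut-2-ene)
Product: 8 [2,6-dihydroxy-4-methoxy-3-(3-methylbut-2-en-1-yl)phenyl][3-(methoxymethoxy)phenyl]methanone
Conditions: 7 (1.05 equiv), 10 % aq. KOH, 0 °C → rt; then dilute HCl
Reagents that add atoms: none
Why: C-alkylation of the ambident acylphloroglucinol dianion (Friedel–Crafts-type C-prenylation) is favoured in water, which solvates the phenoxide oxygens, and the two free ring carbons are equivalent, so only the degree of alkylation has to be held by the stoichiometry.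

Step 5
Reactants: 8 [2,6-dihydroxy-4-methoxy-3-(3-methylbut-2-en-1-yl)phenyl][3-(methoxymethoxy)phenyl]methanone
Product: 9 5-methoxy-2-[3-(methoxymethoxy)benzoyl]-4-(3-methylbut-2-en-1-yl)-1,3-phenylene bis(2,2-dimethylpropanoate)
Conditions: PivCl (3 equiv), Et3N, DMAP (cat.), CH2Cl2, rt
Reagents that add atoms: pivaloyl chloride, CC(C)(C)C(=O)Cl
Why: DMAP-catalysed acylation masks both chelated phenols as hindered esters, which should survive the pH 10.5 buffer of the epoxidation and make the arene too electron-poor to be oxidised.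

Step 6
Reactants: 9 5-methoxy-2-[3-(methoxymethoxy)benzoyl]-4-(3-methylbut-2-en-1-yl)-1,3-phenylene bis(2,2-dimethylpropanoate)
Product: 10 4-{[(2R)-3,3-dimethyloxiran-2-yl]methyl}-5-methoxy-2-[3-(methoxymethoxy)benzoyl]-1,3-phenylene bis(2,2-dimethylpropanoate)
Conditions: Shi ketone (1,2:4,5-di-O-isopropylidene-β-D-erythro-2,3-hexodiulo-2,6-pyranose, from D-fructose, 30 mol %), KHSO5 (as 2KHSO5·KHSO4·K2SO4), K2CO3, n-Bu4NHSO4 (cat.), MeCN/CH2(OMe)2–aq. Na2B4O7 buffer (pH 10.5), 0 °C
Reagents that add atoms: potassium peroxymonosulfate, [K+].[O-]S(=O)(=O)OO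
Why: Shi epoxidation of the trisubstituted olefin by the chiral dioxirane through the spiro transition state should deliver oxygen to the face that makes the CH carbon R, as is the rule for the D-fructose-derived ketone with trans-type and trisubstituted olefins.

Step 7
Reactants: 10 4-{[(2R)-3,3-dimethyloxiran-2-yl]methyl}-5-methoxy-2-[3-(methoxymethoxy)benzoyl]-1,3-phenylene bis(2,2-dimethylpropanoate)
Product: 11 [(2S)-6-hydroxy-2-(2-hydroxypropan-2-yl)-4-methoxy-2,3-dihydro-1-benzofuran-7-yl][3-(methoxymethoxy)phenyl]methanone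
Conditions: NaOMe (3 equiv), MeOH, 0 °C → rt; aq. NH4Cl
Reagents that add atoms: none
Why: Transesterification frees both phenoxides and the one ortho to the epoxide chain opens the oxirane at its secondary carbon in a 5-exo-tet SN2 reaction with inversion (R epoxide → 2S dihydrofuran), attack at the tertiary carbon (6-endo) being disfavoured under basic conditions.

Step 8
Reactants: 12 2-methylbut-3-en-2-ol
Product: 13 tert-butyl 2-methylbut-3-en-2-yl carbonate
Conditions: n-BuLi, THF, 0 °C; then Boc2O, 0 °C → rt; aq. NH4Cl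
Reagents that add atoms: di-tert-butyl dicarbonate, CC(C)(C)OC(=O)OC(=O)OC(C)(C)C
Why: Acylation of the lithium alkoxide of the tertiary allylic alcohol by the dicarbonate is the standard way to the mixed carbonate used for palladium-catalysed tert-prenylation.

Step 9
Reactants: 11 [(2S)-6-hydroxy-2-(2-hydroxypropan-2-yl)-4-methoxy-2,3-dihydro-1-benzofuran-7-yl][3-(methoxymethoxy)phenyl]methanone; 13 tert-butyl 2-methylbut-3-en-2-yl carbonate
Product: 14 {(2S)-2-(2-hydroxypropan-2-yl)-4-methoxy-6-[(2-methylbut-3-en-2-yl)oxy]-2,3-dihydro-1-benzofuran-7-yl}[3-(methoxymethoxy)phenyl]methanone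
Conditions: Pd(PPh3)4 (5 mol %), 13 (1.5 equiv), THF, 0 °C
Reagents that add atoms: none
Why: In this Tsuji–Trost O-allylation zerovalent palladium ionises the carbonate, the liberated tert-butoxide deprotonates the phenol, and the phenoxide attacks the more substituted terminus of the 1,1-dimethylallyl complex under kinetic control at 0 °C, the tertiary alcohol being too weak an acid to compete.

Step 10
Reactants: 14 {(2S)-2-(2-hydroxypropan-2-yl)-4-methoxy-6-[(2-methylbut-3-en-2-yl)oxy]-2,3-dihydro-1-benzofuran-7-yl}[3-(methoxymethoxy)phenyl]methanone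
Product: 15 [(2S)-6-hydroxy-2-(2-hydroxypropan-2-yl)-4-methoxy-5-(3-methylbut-2-en-1-yl)-2,3-dihydro-1-benzofuran-7-yl][3-(methoxymethoxy)phenyl]methanone
Conditions: toluene, 110 °C
Reagents that add atoms: none
Why: Aromatic Claisen rearrangement carries the allyl unit with inversion to C5, the only free ortho carbon, so the 1,1-dimethylallyl ether becomes a C-prenyl group, and tautomerisation restores the chelated phenol.

Step 11
Reactants: 15 [(2S)-6-hydroxy-2-(2-hydroxypropan-2-yl)-4-methoxy-5-(3-methylbut-2-en-1-yl)-2,3-dihydro-1-benzofuran-7-yl][3-(methoxymethoxy)phenyl]methanone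
Product: 16 [(2S)-4-methoxy-5-(3-methylbut-2-en-1-yl)-6-(triethylsilyloxy)-2-[2-(triethylsilyloxy)propan-2-yl]-2,3-dihydro-1-benzofuran-7-yl][3-(methoxymethoxy)phenyl]methanone
Conditions: Et3SiOTf (3 equiv), 2,6-lutidine (5 equiv), CH2Cl2, −78 → 0 °C
Reagents that add atoms: triethylsilyl trifluoromethanesulfonate, CC[Si](CC)(CC)OS(=O)(=O)C(F)(F)F
Why: Silylation with the silyl triflate caps the hindered chelated phenol and the tertiary alcohol in one operation, so that the Grignard reagent of step 15 meets no acidic proton, and at low temperature with a hindered base the aryl acetal should be untouched.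

Step 12
Reactants: 16 [(2S)-4-methoxy-5-(3-methylbut-2-en-1-yl)-6-(triethylsilyloxy)-2-[2-(triethylsilyloxy)propan-2-yl]-2,3-dihydro-1-benzofuran-7-yl][3-(methoxymethoxy)phenyl]methanone
Product: 17 {(2S)-5-[(2E)-4-hydroxy-3-methylbut-2-en-1-yl]-4-methoxy-6-(triethylsilyloxy)-2-[2-(triethylsilyloxy)propan-2-yl]-2,3-dihydro-1-benzofuran-7-yl}[3-(methoxymethoxy)phenyl]methanone
Conditions: SeO2 (0.5 equiv), t-BuOOH (3 equiv, in decane), CH2Cl2, 0 °C → rt
Reagents that add atoms: selenium dioxide (oxygen carrier), O=[Se]=O; tert-butyl hydroperoxide (terminal oxidant), CC(C)(C)OO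
Why: Riley allylic oxidation (ene reaction, then 2,3-sigmatropic shift) attacks the methyl group trans to the chain at the more substituted olefin terminus and so should give the E allylic alcohol, the ring-bound CH2 at the less substituted terminus being left alone.

Step 13
Reactants: 17 {(2S)-5-[(2E)-4-hydroxy-3-methylbut-2-en-1-yl]-4-methoxy-6-(triethylsilyloxy)-2-[2-(triethylsilyloxy)propan-2-yl]-2,3-dihydro-1-benzofuran-7-yl}[3-(methoxymethoxy)phenyl]methanone
Product: 18 {(2S)-5-[(2E)-4-chloro-3-methylbut-2-en-1-yl]-4-methoxy-6-(triethylsilyloxy)-2-[2-(triethylsilyloxy)propan-2-yl]-2,3-dihydro-1-benzofuran-7-yl}[3-(methoxymethoxy)phenyl]methanone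
Conditions: NCS, Me2S, CH2Cl2, −20 → 0 °C
Reagents that add atoms: N-chlorosuccinimide, O=C1CCC(=O)N1Cl
Why: Corey–Kim chlorination turns the primary allylic alcohol into an alkoxysulfonium salt that chloride displaces at the primary carbon, without allylic transposition or loss of the E geometry and under conditions neutral enough for silyl ethers and the acetal.

Step 14
Reactants: 19 4-bromo-2-methylbut-1-ene
Product: 20 (3-methylbut-3-en-1-yl)magnesium bromide
Conditions: Mg turnings, I2 (cat.), Et2O, reflux
Reagents that add atoms: magnesium, [Mg]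
Why: Grignard formation by insertion of magnesium into the primary C–Br bond gives a homoallylic reagent that is configurationally and structurally stable.

Step 15
Reactants: 18 {(2S)-5-[(2E)-4-chloro-3-methylbut-2-en-1-yl]-4-methoxy-6-(triethylsilyloxy)-2-[2-(triethylsilyloxy)propan-2-yl]-2,3-dihydro-1-benzofuran-7-yl}[3-(methoxymethoxy)phenyl]methanone; 20 (3-methylbut-3-en-1-yl)magnesium bromide
Product: 21 {(2S)-4-methoxy-5-[(2R)-5-methyl-2-(prop-1-en-2-yl)hex-5-en-1-yl]-6-(triethylsilyloxy)-2-[2-(triethylsilyloxy)propan-2-yl]-2,3-dihydro-1-benzofuran-7-yl}[3-(methoxymethoxy)phenyl]methanone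
Conditions: Cu(O2C-2-C4H3S) (copper thiophene-2-carboxylate, 5 mol %), (S,S,S)-binaphthol phosphoramidite of bis[1-(2-methoxyphenyl)ethyl]amine (6 mol %), CH2Cl2, −78 °C; 20 (1.3 equiv, Et2O) added over 2 h
Reagents that add atoms: none
Why: Copper-catalysed asymmetric allylic alkylation of a 2-methyl-substituted allylic chloride proceeds by anti SN2′ oxidative addition of the monovalent copper alkyl to a γ-bound allyl trivalent copper species and fast reductive elimination, so the alkyl group enters at the CH carbon and leaves the isopropenyl group behind; the new 2′R centre is set by the chiral ligand alone (reagent control, the ring stereocentre being remote), and slow addition at −78 °C keeps free Grignard reagent away from the doubly ortho-substituted diaryl ketone.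

Step 16
Reactants: 21 {(2S)-4-methoxy-5-[(2R)-5-methyl-2-(prop-1-en-2-yl)hex-5-en-1-yl]-6-(triethylsilyloxy)-2-[2-(triethylsilyloxy)propan-2-yl]-2,3-dihydro-1-benzofuran-7-yl}[3-(methoxymethoxy)phenyl]methanone
Product: 22 [(2S)-6-hydroxy-2-(2-hydroxypropan-2-yl)-4-methoxy-5-[(2R)-5-methyl-2-(prop-1-en-2-yl)hex-5-en-1-yl]-2,3-dihydro-1-benzofuran-7-yl](3-hydroxyphenyl)methanone
Conditions: HCl (dilute, in MeOH), MeOH/THF, 0 °C → rt, stopped as soon as the acetal is consumed
Reagents that add atoms: none
Why: Acid-catalysed methanolysis removes both silyl ethers quickly and the aryl methoxymethyl acetal more slowly, as is routine for prenylated phenols, and neither stereocentre is acidic or ionisable under such mild conditions.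

**Compound list**

1 | methyl 3-hydroxybenzoate | COC(=O)c1cccc(O)c1 | starting material
2 | methyl 3-(methoxymethoxy)benzoate | COCOc1cccc(c1)C(=O)OC | intermediate
3 | 4-methoxy-6-methyl-2H-pyran-2-one | COC1=CC(=O)OC(C)=C1 | starting material
4 | 4-methoxy-6-{2-[3-(methoxymethoxy)phenyl]-2-oxoethyl}-2H-pyran-2-one | COCOc1cccc(c1)C(=O)CC1=CC(OC)=CC(=O)O1 | intermediate
5 | methyl (2E)-3-methoxy-7-[3-(methoxymethoxy)phenyl]-5,7-dioxohept-2-enoate (ester and C4 on the same side; present as its magnesium chelate) | COC(=O)/C=C(/OC)CC(=O)CC(=O)c1cccc(OCOC)c1 | intermediate (not isolated)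
6 | (2,6-dihydroxy-4-methoxyphenyl)[3-(methoxymethoxy)phenyl]methanone | COCOc1cccc(c1)C(=O)c1c(O)cc(OC)cc1O | intermediate
7 | prenyl bromide (1-bromo-3-methylbut-2-ene) | CC(C)=CCBr | starting material
8 | [2,6-dihydroxy-4-methoxy-3-(3-methylbut-2-en-1-yl)phenyl][3-(methoxymethoxy)phenyl]methanone | COCOc1cccc(c1)C(=O)c1c(O)cc(OC)c(CC=C(C)C)c1O | intermediate
9 | 5-methoxy-2-[3-(methoxymethoxy)benzoyl]-4-(3-methylbut-2-en-1-yl)-1,3-phenylene bis(2,2-dimethylpropanoate) | COCOc1cccc(c1)C(=O)c1c(OC(=O)C(C)(C)C)cc(OC)c(CC=C(C)C)c1OC(=O)C(C)(C)C | intermediate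
10 | 4-{[(2R)-3,3-dimethyloxiran-2-yl]methyl}-5-methoxy-2-[3-(methoxymethoxy)benzoyl]-1,3-phenylene bis(2,2-dimethylpropanoate) | COCOc1cccc(c1)C(=O)c1c(OC(=O)C(C)(C)C)cc(OC)c(C[C@H]2OC2(C)C)c1OC(=O)C(C)(C)C | intermediate
11 | [(2S)-6-hydroxy-2-(2-hydroxypropan-2-yl)-4-methoxy-2,3-dihydro-1-benzofuran-7-yl][3-(methoxymethoxy)phenyl]methanone | COCOc1cccc(c1)C(=O)c1c(O)cc(OC)c2C[C@@H](C(C)(C)O)Oc12 | intermediate
12 | 2-methylbut-3-en-2-ol | C=CC(C)(C)O | starting material
13 | tert-butyl 2-methylbut-3-en-2-yl carbonate | C=CC(C)(C)OC(=O)OC(C)(C)C | intermediate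
14 | {(2S)-2-(2-hydroxypropan-2-yl)-4-methoxy-6-[(2-methylbut-3-en-2-yl)oxy]-2,3-dihydro-1-benzofuran-7-yl}[3-(methoxymethoxy)phenyl]methanone | COCOc1cccc(c1)C(=O)c1c(OC(C)(C)C=C)cc(OC)c2C[C@@H](C(C)(C)O)Oc12 | intermediate
15 | [(2S)-6-hydroxy-2-(2-hydroxypropan-2-yl)-4-methoxy-5-(3-methylbut-2-en-1-yl)-2,3-dihydro-1-benzofuran-7-yl][3-(methoxymethoxy)phenyl]methanone | COCOc1cccc(c1)C(=O)c1c(O)c(CC=C(C)C)c(OC)c2C[C@@H](C(C)(C)O)Oc12 | intermediate
16 | [(2S)-4-methoxy-5-(3-methylbut-2-en-1-yl)-6-(triethylsilyloxy)-2-[2-(triethylsilyloxy)propan-2-yl]-2,3-dihydro-1-benzofuran-7-yl][3-(methoxymethoxy)phenyl]methanone | COCOc1cccc(c1)C(=O)c1c(O[Si](CC)(CC)CC)c(CC=C(C)C)c(OC)c2C[C@@H](C(C)(C)O[Si](CC)(CC)CC)Oc12 | intermediate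
17 | {(2S)-5-[(2E)-4-hydroxy-3-methylbut-2-en-1-yl]-4-methoxy-6-(triethylsilyloxy)-2-[2-(triethylsilyloxy)propan-2-yl]-2,3-dihydro-1-benzofuran-7-yl}[3-(methoxymethoxy)phenyl]methanone | COCOc1cccc(c1)C(=O)c1c(O[Si](CC)(CC)CC)c(C/C=C(\C)CO)c(OC)c2C[C@@H](C(C)(C)O[Si](CC)(CC)CC)Oc12 | intermediate
18 | {(2S)-5-[(2E)-4-chloro-3-methylbut-2-en-1-yl]-4-methoxy-6-(triethylsilyloxy)-2-[2-(triethylsilyloxy)propan-2-yl]-2,3-dihydro-1-benzofuran-7-yl}[3-(methoxymethoxy)phenyl]methanone | COCOc1cccc(c1)C(=O)c1c(O[Si](CC)(CC)CC)c(C/C=C(\C)CCl)c(OC)c2C[C@@H](C(C)(C)O[Si](CC)(CC)CC)Oc12 | intermediate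
19 | 4-bromo-2-methylbut-1-ene | C=C(C)CCBr | starting material
20 | (3-methylbut-3-en-1-yl)magnesium bromide | C=C(C)CC[Mg]Br | intermediate
21 | {(2S)-4-methoxy-5-[(2R)-5-methyl-2-(prop-1-en-2-yl)hex-5-en-1-yl]-6-(triethylsilyloxy)-2-[2-(triethylsilyloxy)propan-2-yl]-2,3-dihydro-1-benzofuran-7-yl}[3-(methoxymethoxy)phenyl]methanone | COCOc1cccc(c1)C(=O)c1c(O[Si](CC)(CC)CC)c(C[C@@H](CCC(C)=C)C(C)=C)c(OC)c2C[C@@H](C(C)(C)O[Si](CC)(CC)CC)Oc12 | intermediate
22 | [(2S)-6-hydroxy-2-(2-hydroxypropan-2-yl)-4-methoxy-5-[(2R)-5-methyl-2-(prop-1-en-2-yl)hex-5-en-1-yl]-2,3-dihydro-1-benzofuran-7-yl](3-hydroxyphenyl)methanone | C=C(C)CC[C@H](Cc1c(O)c(C(=O)c2cccc(O)c2)c2c(c1OC)C[C@@H](C(C)(C)O)O2)C(=C)C | target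

**Step count and risks**

Total step count: 16 (14 in the main line, plus the preparation of carbonate 13 and of Grignard reagent 20).
Longest linear sequence: 14 steps (1, 2, 3, 4, 5, 6, 7, 9, 10, 11, 12, 13, 15, 16) from methyl 3-hydroxybenzoate.

Steps most likely to fail:

1. Step 15. The Grignard reagent may add to the diaryl ketone, direct SN2 displacement may compete with SN2′ attack, and the crowded, doubly ortho-substituted benzyl group next to the reacting carbon may weaken facial discrimination. Fallback, from 18 back to 21: Grignard reagent 20 is transmetallated with ZnCl2 (0.5 equiv) to bis(3-methylbut-3-en-1-yl)zinc F1, a nucleophile that does not add to ketones. Chloride 18 is then alkylated with F1 under (CuOTf)2·C6H6 and the same phosphoramidite class in THF at −40 °C, which should give 21 directly. If catalyst control stays incomplete, the two C2′ epimers are diastereomers because of the ring stereocentre and should be separable by preparative HPLC at the stage of 21.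

2. Step 16. While the unactivated aryl acetal is being cleaved, the freed C6 phenol may add to the protonated isopropenyl group (chroman formation), the terminal olefins may take up methanol or migrate, and the tertiary alcohol may ionise. Fallback, from 21 back to 22: the acetal is removed under aprotic conditions with ZnBr2 and n-PrSH in CH2Cl2 at 0 °C within minutes, the thiol capturing the oxocarbenium fragment, to give {(2S)-4-methoxy-5-[(2R)-5-methyl-2-(prop-1-en-2-yl)hex-5-en-1-yl]-6-(triethylsilyloxy)-2-[2-(triethylsilyloxy)propan-2-yl]-2,3-dihydro-1-benzofuran-7-yl}(3-hydroxyphenyl)methanone F2. The silyl ethers are then cleaved with Bu4NF buffered with AcOH in THF at 0 °C → rt to give 22.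

3. Step 4. O-alkylation and over-alkylation (3,5-diprenylation and geminal diprenylation with loss of aromaticity) may compete with mono C-prenylation. Fallback, from 6 back to 8: diol 6 is mono-O-alkylated with carbonate 13 (1.1 equiv) and Pd(PPh3)4 in THF at 0 °C, as in step 9, to give {2-hydroxy-4-methoxy-6-[(2-methylbut-3-en-2-yl)oxy]phenyl}[3-(methoxymethoxy)phenyl]methanone F3. Heating F3 in toluene at 110 °C should then transfer the allyl unit to the adjacent free carbon by aromatic Claisen rearrangement and give 8.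

Further compounds
F1 | step 15 | bis(3-methylbut-3-en-1-yl)zinc | C=C(C)CC[Zn]CCC(C)=C
F2 | step 16 | {(2S)-4-methoxy-5-[(2R)-5-methyl-2-(prop-1-en-2-yl)hex-5-en-1-yl]-6-(triethylsilyloxy)-2-[2-(triethylsilyloxy)propan-2-yl]-2,3-dihydro-1-benzofuran-7-yl}(3-hydroxyphenyl)methanone | Oc1cccc(c1)C(=O)c1c(O[Si](CC)(CC)CC)c(C[C@@H](CCC(C)=C)C(C)=C)c(OC)c2C[C@@H](C(C)(C)O[Si](CC)(CC)CC)Oc12
F3 | step 4 | {2-hydroxy-4-methoxy-6-[(2-methylbut-3-en-2-yl)oxy]phenyl}[3-(methoxymethoxy)phenyl]methanone | COCOc1cccc(c1)C(=O)c1c(O)cc(OC)cc1OC(C)(C)C=C
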